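5 questions stand on 4 flasks of one charge, with free catalyst at 2.45 % of the starting material, held 4.0 d at different temperatures: which flask holds the highest target, and how much each holds.

| flask | starting material | free catalyst | temperature | remark | time |
|---|---|---|---|---|---|
| midnight | 0.53 M | 18 mM | 4 °C | run made earlier |  |
| summer | 0.53 M | 29 mM | 45 °C | run made earlier |  |
| beta | 0.53 M | 13 mM | −15 °C |  | 4.0 d |
| delta | 0.53 M | 13 mM | 60 °C |  | 4.0 d |
| epsilon | 0.53 M | 13 mM | 10 °C |  | 4.0 d |
| eta | 0.53 M | 13 mM | 35 °C |  | 4.0 d |

| run | time / h | target / % | starting material / % |
|---|---|---|---|
| midnight | 6.00 | 0.1 | 96.5 |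
| midnight | 12.0 | 0 | 96.5 |
| midnight | 20.0 | 0.2 | 96.4 |
| midnight | 30.0 | 0 | 95.7 |
| midnight | 40.0 | 1.2 | 95.6 |
| midnight | 50.0 | 0.4 | 96.0 |
| summer | 0.333 | 1.9 | 93.4 |
| summer | 1.00 | 7.0 | 86.7 |
| summer | 1.50 | 12.0 | 82.5 |
| summer | 2.50 | 18.5 | 73.8 |
| summer | 4.00 | 26.2 | 59.1 |
| summer | 5.00 | 32.6 | 50.0 |
| summer | 6.00 | 36.1 | 41.4 |

(each reading ± 0.5 percentage points)

- the numbers in the tables scatter by 0.5 percentage points (one standard deviation)

* the flask that comes out highest in amount of target, in percent of the starting material charged, or "all alike" when all lie within 1.5 percentage points (beta / delta / epsilon / eta / all alike)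
* target at the end, in percent of the starting material charged, beta
* target at the end, in percent of the starting material charged, delta
* target at the end, in percent of the starting material charged, epsilon
* target at the end, in percent of the starting material charged, eta

In the midnight run starting material stands 3.50 % below the charge at the first reading, beside catalyst at 3.40 % of the charge, so it seems to sit on the catalyst one to one. In the summer run it then falls in a straight line, zero order, and that line gives an emptying time, the time the feed needs for one whole charge: 10.9 h.

Two people read this differently. The heater takes one step, first order in starting material and in free catalyst, with reacted starting material read as target. The heater points to the readings: midnight shows 0.4 % target at 50.0 h, while summer, hotter and with more free catalyst, shows 36.1 % at 6.00 h, and so the heater expects the highest target in delta, the hottest of the four flasks.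

The keeper adds up the summer run at 6.00 h: starting material, target and the share on the catalyst leave 17.0 % of the charge missing. Taking the mean target as 0.5 of its last reading, the target lifetime is 6.36 h. Delta, hotter than summer, sits 4.0 d, which is 15.1 such lifetimes even at summer's rate, so the keeper expects little target there.

My own reckoning follows the keeper. Call N the emptying time counted in target lifetimes: 1.71 in summer. With f the fraction of the charge reacted, target obeys dP/df = one − NP, so the target share is (one − exp(−Nf))/N, a selectivity curve with time gone from it. I assume that the feed goes with the catalyst and that making and loss warm alike. The exposure number, emptying time over target lifetime, is then 3.82 in the four flasks, and at f = one the target stands at 25.6 %. Midnight moved 0.5 percentage points of its starting material between its first and last readings, so I expect beta and epsilon far below f = one, and delta to lose its target after passing f = one. I commit to eta, near that figure.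

The forecast sides with the keeper: eta highest, with 0.03 % in beta, 0.1 % in delta, 2.7 % in epsilon and 30 % in eta, on the ground that “the target itself decays”. Its eta stands above my figure.

The simulation gives eta: 15.6 % in eta, 3.12 % in epsilon, 0.00520 % in beta, 0 % in delta.

    catalyst intermediate A ⇌ catalyst intermediate B (K = 15.0, k = 2.20 h⁻¹, Ea = 93.0 kJ mol⁻¹, ΔH = −43.0 kJ mol⁻¹)
    catalyst intermediate B → free catalyst + target (k = 0.730 h⁻¹, Ea = 105 kJ mol⁻¹)
    starting material + free catalyst → catalyst intermediate A (k = 39.0 L mol⁻¹ h⁻¹, Ea = 44.0 kJ mol⁻¹)
    target → over-reaction product (k = 0.0440 h⁻¹, Ea = 94.0 kJ mol⁻¹)
    (constants at 35 °C)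

Target at 4.0 d is highest at 32.3 °C, and from beta to epsilon the heater's hotter-gives-more holds. Eta ends 14 points under the forecast, with 0.0113 % of its starting material left. At 2.00 d eta held f = 58.7 % as target and over-reaction product together, for which the exposure number gives 23.4 % target, and it held 24.4 %. Epsilon at 40.0 d held f = 36.8 % as target and over-reaction product together, for which the exposure number gives 19.8 % target, and it held 18.1 %.

(The readings come from a simulation for an exercise, and the scatter is random.)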